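Retrosynthesis: (i) remove the allyl ester and the formate, then cut the C5–CH2O bond of the cyclohexenone (C1 bears the propanoic acid, C2 the cyclohexyl, C5 the CH2O group, C6 is C=O); (ii) cut the enone ring at C1=C2 (aldol) and C4–C5 (Michael), leaving a vinyl ketone on C1' and a β-keto diester that carries the propanoate centre; (iii) cut the C2'–C3' bond of the trimethylcyclohexane (C1' quaternary, C2' ring CH2, C3' CMe2), leaving an acyclic α-quaternary aldehyde made from geraniol.
Forward: geraniol → epoxide → quaternary aldehyde (1,2-shift) → sulfonylhydrazone → trimethylcyclohexane ring (radical closure) → acid → vinyl ketone → Robinson annulation to the cyclohexenone → hydroxymethylation at C5 → formate → free acid.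
Enabling feature: C2' is an unsubstituted CH2 between two fully substituted carbons, so C3' can be a tertiary radical made from a prenyl-type alkene and C2' can be the aldehyde arm on C1', whose hydrazone nitrogen leaves as N2; both carbons are electrophilic in character and are joined reductively.
Stereochemistry: C1' comes from the Sharpless epoxidation of geraniol, relayed by a stereospecific 1,2-shift; the propanoate centre comes from commercial methyl (S)-3-bromo-2-methylpropanoate; C5 is set late by a catalyst-controlled aldol reaction with formaldehyde and kept under non-basic conditions.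

Key step: step 5

Assumption: the 1,2-shift of step 3 is taken as antiperiplanar (inversion at the migration terminus), the normal course of this rearrangement, which is why D-(−)-diethyl tartrate is used in step 1, and its antipode would be used if the sense proved opposite; in step 13 whichever ligand enantiomer gives the 5S centre is taken.

Step 1
Reactants: 1 geraniol, (2E)-3,7-dimethylocta-2,6-dien-1-ol
Product: 2 [(2R,3R)-3-methyl-3-(4-methylpent-3-en-1-yl)oxiran-2-yl]methanol
Conditions: Ti(OiPr)4 (5 mol%), D-(−)-diethyl tartrate (6 mol%), t-BuOOH, 4 Å MS, CH2Cl2, −20 °C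
Reagents that add atoms: tert-butyl hydroperoxide, CC(C)(C)OO
Why: Sharpless asymmetric epoxidation is hydroxyl-directed, so only the allylic 2,3-alkene should react, and the D-tartrate complex should deliver oxygen to the face that gives the (2R,3R) epoxide.

Step 2
Reactants: 2 [(2R,3R)-3-methyl-3-(4-methylpent-3-en-1-yl)oxiran-2-yl]methanol
Product: 3 tert-butyl(dimethyl){[(2R,3R)-3-methyl-3-(4-methylpent-3-en-1-yl)oxiran-2-yl]methoxy}silane
Conditions: TBSCl, imidazole, DMF, 0 °C → rt
Reagents that add atoms: tert-butyl(chloro)dimethylsilane, CC(C)(C)[Si](C)(C)Cl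
Why: Standard silylation of a primary alcohol should give the silyl ether that the following Lewis-acid rearrangement requires, without touching either stereocentre.

Step 3
Reactants: 3 tert-butyl(dimethyl){[(2R,3R)-3-methyl-3-(4-methylpent-3-en-1-yl)oxiran-2-yl]methoxy}silane
Product: 4 (2R)-2-{[tert-butyl(dimethyl)silyl]oxymethyl}-2,6-dimethylhept-5-enal
Conditions: MeAl(OC6H2-2,6-tBu2-4-Br)2 (from Me3Al and the phenol), CH2Cl2, −78 °C
Reagents that add atoms: none
Why: In this semipinacol-type rearrangement of an epoxy silyl ether to a β-siloxy aldehyde the bulky aluminium Lewis acid should open the epoxide at the tertiary carbon while the siloxymethyl group shifts antiperiplanar with inversion, so the epoxide chirality becomes the (R) quaternary centre (the future C1').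

Step 4
Reactants: 4 (2R)-2-{[tert-butyl(dimethyl)silyl]oxymethyl}-2,6-dimethylhept-5-enal
Product: 5 N'-[(1E,2S)-2-{[tert-butyl(dimethyl)silyl]oxymethyl}-2,6-dimethylhept-5-en-1-ylidene]-4-methylbenzenesulfonohydrazide
Conditions: TsNHNH2, MeOH, rt
Reagents that add atoms: 4-methylbenzenesulfonohydrazide, Cc1ccc(cc1)S(=O)(=O)NN
Why: Condensation of the non-enolisable aldehyde with tosylhydrazide should give the (E)-hydrazone, the quaternary centre being unable to epimerise (its descriptor changes to S by priority only).

Step 5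
Reactants: 5 N'-[(1E,2S)-2-{[tert-butyl(dimethyl)silyl]oxymethyl}-2,6-dimethylhept-5-en-1-ylidene]-4-methylbenzenesulfonohydrazide
Product: 8 tert-butyl(dimethyl){[(1S)-1,3,3-trimethylcyclohexyl]methoxy}silane, via cyclised sulfonylhydrazide 6 (not isolated), via alkyldiazene 7 (not isolated)
Conditions: Fe(acac)3 (0.5 equiv), PhSiH3 (3 equiv), EtOH/THF, 60 °C; then NaOAc, EtOH, 80 °C
Reagents that add atoms: none
Why: Proposed new method: an iron hydride generated from Fe(acac)3 and PhSiH3 transfers a hydrogen atom to C4' of the trisubstituted alkene (Markovnikov sense), the resulting tertiary C3' radical adds to the hydrazone carbon C2', the hydrazinyl radical is reduced by divalent iron and protonated to hydrazide 6, and acetate-induced loss of sulfinate gives diazene 7, which expels N2 and leaves C2' as the ring CH2, so two carbons of electrophilic character (Markovnikov carbon of an alkene, aldehyde carbon) are joined reductively. The closest known reactions are the Fe(acac)3/PhSiH3 hydromethylation of unactivated alkenes with a formaldehyde N-sulfonylhydrazone followed by thermal denitrogenation and the hydrogen-atom-transfer cyclisation of alkenes onto tethered ketone tosylhydrazones; untested is the ring-closing use on an aldehyde-derived hydrazone next to a quaternary carbon with denitrogenation in the same flask. The cyclohexane closes in the 6-exo-trig mode (C=N carbon in the ring and nitrogen outside). No stereocentre is created, because C3' bears two methyl groups and the C2' centre of 6 is erased with N2, and the C1' centre from step 3 is neither radical nor enolisable at any stage and is therefore kept. The step needs hydrogen-atom transfer only to the electron-rich alkene and cyclisation faster than reduction of the tertiary radical; the single alkene in 5, the polarity match of a nucleophilic tertiary radical with the electron-poor C=N, the geminal substitution at C1' (Thorpe–Ingold effect) and the inert silyl ether secure both.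

Step 6
Reactants: 8 tert-butyl(dimethyl){[(1S)-1,3,3-trimethylcyclohexyl]methoxy}silane
Product: 9 (1S)-1,3,3-trimethylcyclohexane-1-carboxylic acid
Conditions: CrO3, H2SO4, acetone/H2O, 0 °C → rt
Reagents that add atoms: water, O
Why: Jones oxidation should cleave the primary silyl ether in the acidic medium and oxidise the neopentyl alcohol through the aldehyde hydrate to the acid, the quaternary centre having no α-hydrogen to lose.

Step 7
Reactants: 9 (1S)-1,3,3-trimethylcyclohexane-1-carboxylic acid
Product: 11 1-[(1S)-1,3,3-trimethylcyclohexyl]prop-2-en-1-one, via acid chloride 10 (not isolated)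
Conditions: (COCl)2, DMF (cat.), CH2Cl2, 0 °C → rt; then CH2=CHSnBu3, PdCl2(PPh3)2 (3 mol%), THF, 50 °C
Reagents that add atoms: tributyl(vinyl)stannane, C=C[Sn](CCCC)(CCCC)CCCC; oxalyl chloride, O=C(Cl)C(=O)Cl (chlorine of 10 only)
Why: Stille acylation of the acid chloride with a vinylstannane should give the vinyl ketone directly and without over-addition, leaving the adjacent quaternary centre untouched.

Step 8
Reactants: 12 methyl (2S)-3-bromo-2-methylpropanoate; 13 methyl 3-chloro-3-oxopropanoate
Product: 15 dimethyl (2R)-2-methyl-4-oxohexanedioate, via alkylzinc bromide 14 (not isolated)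
Conditions: Zn dust, I2 (5 mol%), DMA, 70 °C; then 13, PdCl2(PPh3)2 (5 mol%), THF, 0 °C → rt
Reagents that add atoms: zinc, [Zn] (metal of 14 only)
Why: Zinc insertion should give a β-ester alkylzinc whose stereocentre is not the metal-bearing carbon, and Negishi acylation then forms the β-keto ester with that centre unchanged (S → R by priority only).

Step 9
Reactants: 11 1-[(1S)-1,3,3-trimethylcyclohexyl]prop-2-en-1-one; 15 dimethyl (2R)-2-methyl-4-oxohexanedioate
Product: 17 methyl 3-[(2R)-1-methoxy-1-oxopropan-2-yl]-2-oxo-4-[(1S)-1,3,3-trimethylcyclohexyl]cyclohex-3-ene-1-carboxylate (both C1 epimers), via Michael adduct 16 (not isolated)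
Conditions: DBU (10 mol%), CH2Cl2, 0 °C → rt; then TsOH·H2O (20 mol%), toluene, reflux (Dean–Stark)
Reagents that add atoms: none
Why: In this Robinson annulation the doubly activated methylene of 15 should add to the vinyl ketone and the remaining α-methylene, the only one that can reach the ketone beside C1' through a six-membered ring, should then close by acid-catalysed aldol condensation, the acid medium sparing the ester α-centre while the ester-bearing ring carbon forms unselectively and is removed in step 10.

Step 10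
Reactants: 17 methyl 3-[(2R)-1-methoxy-1-oxopropan-2-yl]-2-oxo-4-[(1S)-1,3,3-trimethylcyclohexyl]cyclohex-3-ene-1-carboxylate
Product: 19 (2R)-2-{6-oxo-2-[(1S)-1,3,3-trimethylcyclohexyl]cyclohex-1-en-1-yl}propanoic acid, via keto diacid 18 (not isolated)
Conditions: LiOH, THF/MeOH/H2O, rt; then 2 M HCl, 50 °C
Reagents that add atoms: lithium hydroxide, [Li+].[OH-]
Why: Saponification of both methyl esters followed by acidification should decarboxylate only the β-keto acid, while the propanoic acid (a γ-keto acid) stays and its α-centre is shielded as the carboxylate once hydrolysed.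

Step 11
Reactants: 19 (2R)-2-{6-oxo-2-[(1S)-1,3,3-trimethylcyclohexyl]cyclohex-1-en-1-yl}propanoic acid
Product: 20 prop-2-en-1-yl (2R)-2-{6-oxo-2-[(1S)-1,3,3-trimethylcyclohexyl]cyclohex-1-en-1-yl}propanoate
Conditions: allyl bromide, K2CO3, DMF, rt
Reagents that add atoms: allyl bromide, C=CCBr
Why: O-Alkylation of the carboxylate under carbonate should give the allyl ester without forming an enolate at the α-centre or on the enone.

Step 12
Reactants: 20 prop-2-en-1-yl (2R)-2-{6-oxo-2-[(1S)-1,3,3-trimethylcyclohexyl]cyclohex-1-en-1-yl}propanoate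
Product: 21 prop-2-en-1-yl (2R)-2-{2-[(1S)-1,3,3-trimethylcyclohexyl]-6-[(trimethylsilyl)oxy]cyclohexa-1,5-dien-1-yl}propanoate
Conditions: LiN(iPr)2 (1.05 equiv), TMSCl, THF, −78 °C
Reagents that add atoms: chlorotrimethylsilane, C[Si](C)(C)Cl
Why: Kinetic deprotonation of the enone at the unhindered C5 methylene with in situ silylation should give the cross-conjugated silyl dienol ether, this proton being removed faster than the hindered tertiary α-hydrogen of the ester.

Step 13
Reactants: 21 prop-2-en-1-yl (2R)-2-{2-[(1S)-1,3,3-trimethylcyclohexyl]-6-[(trimethylsilyl)oxy]cyclohexa-1,5-dien-1-yl}propanoate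
Product: 22 prop-2-en-1-yl (2R)-2-{(5S)-5-(hydroxymethyl)-6-oxo-2-[(1S)-1,3,3-trimethylcyclohexyl]cyclohex-1-en-1-yl}propanoate
Conditions: Sc(OTf)3 (10 mol%), C2-symmetric 6,6'-bis(1-hydroxy-2,2-dimethylpropyl)-2,2'-bipyridine (12 mol%, enantiomer chosen for 5S), aq. HCHO, DME/H2O, −20 °C
Reagents that add atoms: formaldehyde, C=O
Why: In this catalytic asymmetric Mukaiyama aldol reaction with aqueous formaldehyde (hydroxymethylation) the chiral scandium–bipyridine complex should select the face of the enol ether and so set the 5S centre under catalyst control, in a non-basic medium that avoids epimerisation and retro-aldol cleavage.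

Step 14
Reactants: 22 prop-2-en-1-yl (2R)-2-{(5S)-5-(hydroxymethyl)-6-oxo-2-[(1S)-1,3,3-trimethylcyclohexyl]cyclohex-1-en-1-yl}propanoate
Product: 23 prop-2-en-1-yl (2R)-2-{(5S)-5-[(formyloxy)methyl]-6-oxo-2-[(1S)-1,3,3-trimethylcyclohexyl]cyclohex-1-en-1-yl}propanoate
Conditions: HCO2COCH3 (acetic formic anhydride), pyridine, CH2Cl2, −20 °C
Reagents that add atoms: acetic formic anhydride, CC(=O)OC=O
Why: The primary alcohol should attack the more electrophilic formyl carbon of the mixed anhydride, and the cold, weakly basic conditions should preserve the C5 centre and avoid β-elimination.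

Step 15
Reactants: 23 prop-2-en-1-yl (2R)-2-{(5S)-5-[(formyloxy)methyl]-6-oxo-2-[(1S)-1,3,3-trimethylcyclohexyl]cyclohex-1-en-1-yl}propanoate
Product: 24 (2R)-2-{(5S)-5-[(formyloxy)methyl]-6-oxo-2-[(1S)-1,3,3-trimethylcyclohexyl]cyclohex-1-en-1-yl}propanoic acid
Conditions: Pd(PPh3)4 (5 mol%), PhSiH3 (2 equiv), CH2Cl2, rt; aqueous work-up
Reagents that add atoms: none
Why: Tsuji–Trost deallylation with a silane as allyl acceptor is neutral, so the formate, the β-acyloxy ketone and both epimerisable centres should survive.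

Compound list
1 | geraniol, (2E)-3,7-dimethylocta-2,6-dien-1-ol | CC(C)=CCC/C(C)=C/CO | starting material
2 | [(2R,3R)-3-methyl-3-(4-methylpent-3-en-1-yl)oxiran-2-yl]methanol | OC[C@H]1O[C@]1(C)CCC=C(C)C | intermediate
3 | tert-butyl(dimethyl){[(2R,3R)-3-methyl-3-(4-methylpent-3-en-1-yl)oxiran-2-yl]methoxy}silane | CC(C)(C)[Si](C)(C)OC[C@H]1O[C@]1(C)CCC=C(C)C | intermediate
4 | (2R)-2-{[tert-butyl(dimethyl)silyl]oxymethyl}-2,6-dimethylhept-5-enal | O=C[C@@](C)(CO[Si](C)(C)C(C)(C)C)CCC=C(C)C | intermediate
5 | N'-[(1E,2S)-2-{[tert-butyl(dimethyl)silyl]oxymethyl}-2,6-dimethylhept-5-en-1-ylidene]-4-methylbenzenesulfonohydrazide | Cc1ccc(cc1)S(=O)(=O)N/N=C/[C@@](C)(CO[Si](C)(C)C(C)(C)C)CCC=C(C)C | intermediate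
6 | N'-[(2S)-2-{[tert-butyl(dimethyl)silyl]oxymethyl}-2,6,6-trimethylcyclohexyl]-4-methylbenzenesulfonohydrazide (C1 epimers) | Cc1ccc(cc1)S(=O)(=O)NNC1[C@@](C)(CO[Si](C)(C)C(C)(C)C)CCCC1(C)C | intermediate (not isolated)
7 | [(2S)-2-{[tert-butyl(dimethyl)silyl]oxymethyl}-2,6,6-trimethylcyclohexyl]diazene (C1 epimers) | N=NC1[C@@](C)(CO[Si](C)(C)C(C)(C)C)CCCC1(C)C | intermediate (not isolated)
8 | tert-butyl(dimethyl){[(1S)-1,3,3-trimethylcyclohexyl]methoxy}silane | CC(C)(C)[Si](C)(C)OC[C@@]1(C)CCCC(C)(C)C1 | intermediate
9 | (1S)-1,3,3-trimethylcyclohexane-1-carboxylic acid | OC(=O)[C@@]1(C)CCCC(C)(C)C1 | intermediate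
10 | (1S)-1,3,3-trimethylcyclohexane-1-carbonyl chloride | ClC(=O)[C@@]1(C)CCCC(C)(C)C1 | intermediate (not isolated)
11 | 1-[(1S)-1,3,3-trimethylcyclohexyl]prop-2-en-1-one | C=CC(=O)[C@@]1(C)CCCC(C)(C)C1 | intermediate
12 | methyl (2S)-3-bromo-2-methylpropanoate | COC(=O)[C@H](C)CBr | starting material
13 | methyl 3-chloro-3-oxopropanoate (methyl malonyl chloride) | COC(=O)CC(=O)Cl | starting material
14 | bromo[(2S)-3-methoxy-2-methyl-3-oxopropyl]zinc | COC(=O)[C@H](C)C[Zn]Br | intermediate (not isolated)
15 | dimethyl (2R)-2-methyl-4-oxohexanedioate | COC(=O)[C@H](C)CC(=O)CC(=O)OC | intermediate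
16 | dimethyl (2R)-2-methyl-4-oxo-5-{3-oxo-3-[(1S)-1,3,3-trimethylcyclohexyl]propyl}hexanedioate (C5 epimers) | COC(=O)[C@H](C)CC(=O)C(CCC(=O)[C@@]1(C)CCCC(C)(C)C1)C(=O)OC | intermediate (not isolated)
17 | methyl 3-[(2R)-1-methoxy-1-oxopropan-2-yl]-2-oxo-4-[(1S)-1,3,3-trimethylcyclohexyl]cyclohex-3-ene-1-carboxylate (C1 epimers) | COC(=O)[C@H](C)C1=C([C@@]2(C)CCCC(C)(C)C2)CCC(C(=O)OC)C1=O | intermediate
18 | 3-[(1R)-1-carboxyethyl]-2-oxo-4-[(1S)-1,3,3-trimethylcyclohexyl]cyclohex-3-ene-1-carboxylic acid (C1 epimers) | C[C@@H](C(=O)O)C1=C([C@@]2(C)CCCC(C)(C)C2)CCC(C(=O)O)C1=O | intermediate (not isolated)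
19 | (2R)-2-{6-oxo-2-[(1S)-1,3,3-trimethylcyclohexyl]cyclohex-1-en-1-yl}propanoic acid | C[C@@H](C(=O)O)C1=C([C@@]2(C)CCCC(C)(C)C2)CCCC1=O | intermediate
20 | prop-2-en-1-yl (2R)-2-{6-oxo-2-[(1S)-1,3,3-trimethylcyclohexyl]cyclohex-1-en-1-yl}propanoate | C=CCOC(=O)[C@H](C)C1=C([C@@]2(C)CCCC(C)(C)C2)CCCC1=O | intermediate
21 | prop-2-en-1-yl (2R)-2-{2-[(1S)-1,3,3-trimethylcyclohexyl]-6-[(trimethylsilyl)oxy]cyclohexa-1,5-dien-1-yl}propanoate | C=CCOC(=O)[C@H](C)C1=C([C@@]2(C)CCCC(C)(C)C2)CCC=C1O[Si](C)(C)C | intermediate
22 | prop-2-en-1-yl (2R)-2-{(5S)-5-(hydroxymethyl)-6-oxo-2-[(1S)-1,3,3-trimethylcyclohexyl]cyclohex-1-en-1-yl}propanoate | C=CCOC(=O)[C@H](C)C1=C([C@@]2(C)CCCC(C)(C)C2)CC[C@@H](CO)C1=O | intermediate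
23 | prop-2-en-1-yl (2R)-2-{(5S)-5-[(formyloxy)methyl]-6-oxo-2-[(1S)-1,3,3-trimethylcyclohexyl]cyclohex-1-en-1-yl}propanoate | C=CCOC(=O)[C@H](C)C1=C([C@@]2(C)CCCC(C)(C)C2)CC[C@@H](COC=O)C1=O | intermediate
24 | (2R)-2-{(5S)-5-[(formyloxy)methyl]-6-oxo-2-[(1S)-1,3,3-trimethylcyclohexyl]cyclohex-1-en-1-yl}propanoic acid | C[C@@H](C(=O)O)C1=C([C@@]2(C)CCCC(C)(C)C2)CC[C@@H](COC=O)C1=O | target

Total step count: 15. Longest linear sequence: 14 (steps 1–7 and 9–15; step 8 makes the side fragment).

Steps most likely to fail

Step 5 (Proposed new method). The tertiary radical may be reduced (net alkene hydrogenation) before it adds to the hindered C=N, the addition may be slow or reversible, and breakdown of the hydrazide to the CH2 group may be incomplete. The fallback sets out from 4 and returns at 8. Aldehyde 4 itself would serve as radical acceptor: Fe(acac)3/PhSiH3 in EtOH at 60 °C (hydrogen-atom-transfer radical cyclisation onto a tethered carbonyl, 6-exo) should give (2R)-2-{[tert-butyl(dimethyl)silyl]oxymethyl}-2,6,6-trimethylcyclohexan-1-ol F1 as a mixture of carbinol epimers. Conversion with NaH, CS2 and MeI into O-[(2R)-2-{[tert-butyl(dimethyl)silyl]oxymethyl}-2,6,6-trimethylcyclohexyl] S-methyl carbonodithioate F2, then Barton–McCombie deoxygenation (Bu3SnH, AIBN, toluene, reflux), would give 8.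

Step 9. The sequence may stall after the Michael addition, because aldol closure of a branched methylene onto the ketone beside C1' is slow; the double bond may move out of conjugation; and the ester α-centre may epimerise if the conditions have to be forced. The fallback sets out from 11 and returns at 19. Vinyl ketone 11 would be annulated with methyl acetoacetate (same two-stage conditions), whose methyl group closes the ring without the branched substituent, to give methyl 2-oxo-4-[(1S)-1,3,3-trimethylcyclohexyl]cyclohex-3-ene-1-carboxylate F3. Saponification and decarboxylation would give 3-[(1S)-1,3,3-trimethylcyclohexyl]cyclohex-2-en-1-one F4, and bromination followed by dehydrobromination (Br2, then Et3N) would give 2-bromo-3-[(1S)-1,3,3-trimethylcyclohexyl]cyclohex-2-en-1-one F5. Stille coupling with methyl 2-(tributylstannyl)prop-2-enoate would give methyl 2-{6-oxo-2-[(1S)-1,3,3-trimethylcyclohexyl]cyclohex-1-en-1-yl}prop-2-enoate F6, and LiOH would give 2-{6-oxo-2-[(1S)-1,3,3-trimethylcyclohexyl]cyclohex-1-en-1-yl}prop-2-enoic acid F7. Asymmetric hydrogenation of this 2-substituted acrylic acid with Ru(OAc)2[(R)-BINAP] and H2 in MeOH would set the propanoate centre and give 19.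

Step 13. The catalyst may select the faces of this hindered dienol ether poorly, the silyl enol ether may be protodesilylated back to 20, and the new centre may epimerise later. The fallback sets out from 21 and returns at 22. The dienol ether 21 would be hydroxymethylated without a chiral ligand (Yb(OTf)3, aq. HCHO, THF) to give 22 together with its C5 epimer, prop-2-en-1-yl (2R)-2-{(5R)-5-(hydroxymethyl)-6-oxo-2-[(1S)-1,3,3-trimethylcyclohexyl]cyclohex-1-en-1-yl}propanoate F8. The two diastereomers would be separated by chromatography and F8 recycled by base equilibration of the ketone α-centre (DBU, CH2Cl2), so that stereocontrol rests on separation and recycling instead of on a chiral catalyst.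

Further compounds
F1 | step 5 | (2R)-2-{[tert-butyl(dimethyl)silyl]oxymethyl}-2,6,6-trimethylcyclohexan-1-ol (C1 epimers) | OC1[C@@](C)(CO[Si](C)(C)C(C)(C)C)CCCC1(C)C
F2 | step 5 | O-[(2R)-2-{[tert-butyl(dimethyl)silyl]oxymethyl}-2,6,6-trimethylcyclohexyl] S-methyl carbonodithioate (C1 epimers) | CSC(=S)OC1[C@@](C)(CO[Si](C)(C)C(C)(C)C)CCCC1(C)C
F3 | step 9 | methyl 2-oxo-4-[(1S)-1,3,3-trimethylcyclohexyl]cyclohex-3-ene-1-carboxylate (C1 epimers) | COC(=O)C1CCC(=CC1=O)[C@@]2(C)CCCC(C)(C)C2
F4 | step 9 | 3-[(1S)-1,3,3-trimethylcyclohexyl]cyclohex-2-en-1-one | O=C1CCCC(=C1)[C@@]2(C)CCCC(C)(C)C2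
F5 | step 9 | 2-bromo-3-[(1S)-1,3,3-trimethylcyclohexyl]cyclohex-2-en-1-one | O=C1CCCC(=C1Br)[C@@]2(C)CCCC(C)(C)C2
F6 | step 9 | methyl 2-{6-oxo-2-[(1S)-1,3,3-trimethylcyclohexyl]cyclohex-1-en-1-yl}prop-2-enoate | COC(=O)C(=C)C1=C([C@@]2(C)CCCC(C)(C)C2)CCCC1=O
F7 | step 9 | 2-{6-oxo-2-[(1S)-1,3,3-trimethylcyclohexyl]cyclohex-1-en-1-yl}prop-2-enoic acid | OC(=O)C(=C)C1=C([C@@]2(C)CCCC(C)(C)C2)CCCC1=O
F8 | step 13 | prop-2-en-1-yl (2R)-2-{(5R)-5-(hydroxymethyl)-6-oxo-2-[(1S)-1,3,3-trimethylcyclohexyl]cyclohex-1-en-1-yl}propanoate | C=CCOC(=O)[C@H](C)C1=C([C@@]2(C)CCCC(C)(C)C2)CC[C@H](CO)C1=O
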